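In the oak run at 4.00 h the starting material reads 37% and the target 0%, so the product you want is not accumulating, and that reading has to shape the reckoning.

in all of them: starting material 0.10 M

| run | reagent | scavenger | remark | time |
|---|---|---|---|---|
| oak | 1 equiv | 1.1 equiv | run made earlier |  |
| winter | 1.00 equiv | 0.800 equiv |  | 6.0 h |
| dawn | 1.00 equiv | 1.00 equiv |  | 6.0 h |
| midnight | 1.00 equiv | 1.40 equiv |  | 6.0 h |

oak run (percent of the starting material charged)

| time / h | starting material / % | target / % |
|---|---|---|
| 0.333 | 90 | 0 |
| 0.667 | 82 | 2 |
| 1.33 | 68 | 0 |
| 2.00 | 55 | 2 |
| 4.00 | 37 | 0 |

(readings scatter by 2 percentage points)

* part of the starting material that has reacted at the end, winter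
* part of the starting material that has reacted at the end, dawn
* part of the starting material that has reacted at the end, midnight
* what raising the equivalents of scavenger from its lowest to its highest value here does to the part of the starting material that has reacted (changes below 5 percentage points count as none) (it rises / no change / it falls)

- the numbers in the tables scatter with a standard deviation of 2 percentage points
- no earlier run changes the charge of scavenger; that part of a forecast is a guess

Take the run in slow motion, with f the fraction of starting material left and b the fraction of reagent left. My assumption is that a second starting material takes each target as it forms, so one reagent used costs two starting material and b = (1 + f)/2. Write the fall as 2κfb. In the first instants f and b stand near 1, so f falls at 2κ per hour. Late on, b nears 0.5 and the fall becomes pseudo-first-order, κf. Integrating this fall from the first instants onward joins the two ends and gives the pairing clock κ: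

ln[(1 + f)/(2f)] = κt

Oak gives 0.171 h⁻¹ at 2.00 h and 0.154 h⁻¹ at 4.00 h. I take the mean of these readings, κ = 0.163 h⁻¹. In this picture κ scales with the charge of starting material at fixed equivalents. For winter:

κt = 0.978, so f = 23.2%, and reacted = 76.8%

The clock holds no scavenger, so I commit to that figure for winter, dawn and midnight, with no change. If each reagent used costs one scavenger, winter needs 0.384 equiv, less than its 0.800 equiv, but no earlier run varied the scavenger, so this part is a guess.

The forecast gives 72%, 73% and 73%, with no change, and differs from my figure; it holds that “the scavenger, in excess in oak, is evidently removing it as it forms”.

The flasks give 78.4%, 78.1% and 77.9%: no change, a shift of −0.46 percentage points.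

    starting material + reagent → target + released group (k = 0.0280 L mol⁻¹ min⁻¹)
    starting material + target → side product (k = 1.80 L mol⁻¹ min⁻¹)
    starting material + reagent + released group → target + 2 released group (k = 17.0 L² mol⁻² min⁻¹)
    scavenger + released group → scavenged by-product (k = 35.0 L mol⁻¹ min⁻¹)
    starting material + released group ⇌ idle adduct, settled at all times (K = 3.20 L mol⁻¹)

In winter at 1.59 h, target is made at 0.982 of the rate at which it is used up, and its half-life against starting material is 0.10 h, far shorter than the 6.0 h of the run. At the end of winter, target stands at 0.970% and side product at 77.4%, while the clock's 61.6% of reagent compares with 60% in the flask. For the same flask as winter but with 0.025 M of starting material, κ scaled to that charge gives f = 64.4%, and that flask ends with 64.1% of starting material.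

The readings were generated by integration from invented constants; noise was put on by code.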